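Grey and teal carry the same starting material and free catalyst, and teal has extra target, so the gap between these two runs shows what becomes of a surplus of target.

all flasks: free catalyst 20.0 mM

|  | starting material | target | time |
|---|---|---|---|
| grey | 200 mM |  |  |
| red | 100 mM |  |  |
| teal | 200 mM | 60.0 mM |  |
| violet | 100 mM |  |  |
| green | 800 mM |  | 11 min |

- grey run (time / min: [target] / mM): 0.39: 5.9; 1.2: 14.7; 2.3: 26.1; 3.6: 37.7; 5.2: 46.9; 6.9: 53.4; 8.9: 60.7; 11: 62.8
- red run (time / min: [target] / mM): 0.39: 4.3; 1.2: 8.6; 2.3: 15.4; 3.6: 18.9; 5.2: 27.2; 6.9: 29.9; 8.9: 32.5; 11: 33.7
- teal run (time / min: [target] / mM): 0.39: 65.5; 1.2: 69.3; 2.3: 75.4; 3.6: 83.9; 5.2: 90.4; 6.9: 90.7; 8.9: 92.5; 11: 91.8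
- violet run (time / min: [target] / mM): 0.39: 2.1; 1.2: 9.1; 2.3: 16.7; 3.6: 19.7; 5.2: 25.8; 6.9: 29.4; 8.9: 31.9; 11: 33.8

(standard deviation of a reading: 1 mM)

- order of the initial rate in [starting material], near the charge of the grey run, the rate being that where two percent of its starting material are target (one fixed amount of target, the same in the runs compared)
- target in the green run at 11 min, as a share of the starting material charged

- Overall: starting material -> target, with free catalyst as catalyst.
- Constant volume, constant temperature.
- What is held in complexes is read along with the free species.
- An order is taken over about fifteen percent of the charge, up and down.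

The teal-minus-grey gap starts at 60.0 mM and stands at 29.0 mM at 11 min. If making target ignores the target present, that shrinkage gives me the loss constant of target, the first-order constant at which a surplus of target fades, k = 0.0661 min⁻¹.

At 2.3 min the grey run holds 26.1 mM, while red and violet average 16.1 mM. That ratio of 1.63 gives an apparent Michaelis constant Km of 335 mM, so I expect an order of Km/(Km + c(starting material)) = 0.626 at the grey charge.

Grey's mean rate of 11.3 mM min⁻¹ then scales to 21.4 mM min⁻¹ at the green charge. I hold that rate r steady and integrate dc/dt = r − k·c in closed form, c(target) = r(1 − exp(−k·t))/k, which gives 20.9% of the green charge.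

The forecast, reading “partial saturation”, gives an order of 0.57 and a green share of 23.5%, a higher share than mine.

The flask gives an order of 0.62 and a green share of 20.2%, so my share stands 0.70 percentage points above it.

    free catalyst + starting material ⇌ catalyst-substrate complex, settled at all times (4.130 M⁻¹)
    catalyst-substrate complex → target + free catalyst (1.518 min⁻¹)
    2 free catalyst → 2 spent catalyst (3.840 M⁻¹ min⁻¹)
    target → decomposed product (0.06780 min⁻¹)

The green run gives up 8.8 points of its charge through the turning of target into decomposed product: with that step it ends at 20.2%, without it at 29.0%. The loss constant read from teal and grey puts a number on this. Target made evenly over 11 min survives to the share (1 − exp(−k·t))/(k·t) = 0.711, and the green run with that step ends at 0.697 of the green run without it.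

The data are calculated from invented constants, noise included.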